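**Retrosynthetic overview**
1. Endgame: target ⇐ pentaol ⇐ bis-silyl acetonide lactone. The three secondary hydroxyls (C2, C9, C12) are acetylated last; the tertiary C8 and C11 hydroxyls stay free.
2. Key disconnection: C7–C8 and O7–C19 in one operation. The strategy rests on C7 and C8 being adjacent oxygen-bearing carbons shared by the ten-membered ring (C1–C10) and the γ-lactone (C7–O–C19–C17–C8), with C7 allylic to the Z C5=C6 alkene and C8 carrying the C17–C19 propionate unit. The seco compound is a C7 (Z)-enal with the C8 ketone as an α-methyl β-keto ester.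
3. Seco compound ⇐ temporary C2–O–C9 lactone: the lactone carbonyl (C9) is opened by an orthopropiolate acetylide (C8, C17, C19), C9 is set by transfer hydrogenation, and the ynoate is hydrated and C-methylated. C4–C5 comes from B-alkyl Suzuki coupling of a C2 vinyl group with a (Z)-3-iodobut-2-enol unit (C5–C7).
4. Ring A ⇐ Diels–Alder reaction of ethyl (E)-3-methyl-4-oxobut-2-enoate with a 3-silyloxypenta-1,3-diene (C1, C10), then enone → diene → cis-dihydroxylation under the conformational lock of the lactone (C11, C12). C2 is set by catalytic asymmetric vinylation.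
5. Ring order: ring A (step 2), temporary trans-fused lactone (step 7, opened in step 13), then the ten-membered ring and the γ-lactone together (step 20).

Key step: step 20

Numbering: briarane numbering (C1–C20) is used for all intermediates. The α face of ring A is the face carrying H10 in the target; the β face carries the C15 methyl.
Assumption: the (R)-oxazaborolidinium catalyst of step 2 is taken to leave open the C1 Si face of the boron-bound s-trans enal, as its accepted binding model for 2-substituted enals suggests; if the sense were the opposite, the mirror-image catalyst would be used and nothing else changes.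

**Step 1**
Reactants: 1 pent-1-en-3-one
Product: 2 (Z)-3-[(tert-butyldimethylsilyl)oxy]penta-1,3-diene
Conditions: TBSOTf, Et3N, Et2O, 0 °C
Reagents that add atoms: tert-butyldimethylsilyl triflate, CC(C)(C)[Si](C)(C)OS(=O)(=O)C(F)(F)F
Why: Soft enolisation and O-silylation of the ethyl ketone with a silyl triflate and a tertiary amine should give the Z silyl dienol ether, in which the future C11 methyl lies on the outside of the s-cis diene.

**Step 2**
Reactants: 2 (Z)-3-[(tert-butyldimethylsilyl)oxy]penta-1,3-diene; 3 ethyl (E)-3-methyl-4-oxobut-2-enoate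
Product: 4 ring A cycloadduct (C1: CHO and CH3; C10: H and CO2Et trans to CHO; C11: CH3, both epimers; C12(OTBS)=C13)
Conditions: (R)-B-(o-tolyl)-α,α-diphenylprolinol oxazaborolidine·HNTf2 (20 mol%), CH2Cl2, −78 to −40 °C
Reagents that add atoms: none
Why: Catalytic enantioselective Diels–Alder reaction of a 2-substituted enal, in which the boron-bound aldehyde makes C10 the electrophilic terminus that bonds to the nucleophilic C11 end of the silyloxy diene (C12–OSi para to C1), the E dienophile fixes formyl and ester trans, and the catalyst selects the C1 Si face, setting C1 and C10; the C11 epimers are carried on because C11 becomes sp2 in step 4.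

**Step 3**
Reactants: 4 ring A cycloadduct
Product: 5 C12 enone (C13=C14) with C2 aldehyde and C9 ethyl ester
Conditions: Pd(OAc)2 (1.1 equiv), MeCN, rt
Reagents that add atoms: none
Why: Saegusa–Ito oxidation, in which the palladium enolate at C13 can undergo β-hydride elimination only from C14, giving the C13=C14 enone without touching C1 or C10.

**Step 4**
Reactants: 5 C12 enone
Product: 6 11,13-dienyl C12 triflate
Conditions: PhNTf2, then KN(SiMe3)2 added slowly, THF, −78 °C
Reagents that add atoms: N-phenylbis(trifluoromethanesulfonimide), O=S(=O)(N(c1ccccc1)S(=O)(=O)C(F)(F)F)C(F)(F)F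
Why: Enol triflate formation, in which C11–H is the only enolisable position of the enone (C1 is quaternary) so the cross-conjugated dienolate is trapped on oxygen and C11 becomes sp2, while the neopentyl, non-enolisable C2 aldehyde is expected to survive in-situ trapping at −78 °C.

**Step 5**
Reactants: 6 11,13-dienyl C12 triflate
Product: 7 diene aldehyde (C11(CH3)=C12–C13=C14; C1: CHO and CH3; C10: CO2Et)
Conditions: Pd(OAc)2 (5 mol%), PPh3, HCO2H, n-Bu3N, DMF, 60 °C
Reagents that add atoms: none
Why: Palladium-catalysed formate reduction of an enol triflate (oxidative addition, formate exchange, decarboxylation, C–H reductive elimination) should give the 1,3-diene and leave aldehyde and ester untouched.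

**Step 6**
Reactants: 7 diene aldehyde
Product: 8 (2R)-allylic alcohol (C2: OH and vinyl) with C9 ethyl ester
Conditions: Zn(CH=CH2)2 (prepared separately), (+)-MIB [(2R)-3-exo-morpholinoisoborneol] (10 mol%), toluene, 0 °C; aq. NH4Cl
Reagents that add atoms: divinylzinc, C=C[Zn]C=C
Why: Amino-alcohol-catalysed enantioselective addition of a diorganozinc to an aldehyde, in which the (+)-ligand–zinc complex delivers vinyl to the Re face of the C2 aldehyde under reagent control (2R) and the reagent does not add to the ester.

**Step 7**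
Reactants: 8 (2R)-allylic alcohol
Product: 9 trans-fused C2–O–C9 γ-lactone (C2 vinyl cis to the C15 methyl; ring A 11,13-diene)
Conditions: PPTS (cat.), toluene, 70 °C, 4 Å MS
Reagents that add atoms: none
Why: Acid-catalysed intramolecular transesterification of the γ-hydroxy ester gives the trans-fused γ-lactone (C2 and C9 are trans on C1/C10), which locks C2 and C9 equatorial and the C15 methyl axial on ring A for the next step.

**Step 8**
Reactants: 9 trans-fused dienyl lactone
Product: 10 11α,12α-diol (C11: OH and CH3; C12: OH; C13=C14 retained)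
Conditions: OsO4 (2 mol%), NMO, acetone/H2O, 0 °C
Reagents that add atoms: N-methylmorpholine N-oxide, C[N+]1([O-])CCOCC1; water, O
Why: Upjohn dihydroxylation, in which osmylation should take the electron-rich trisubstituted C11=C12 end of the diene in preference to C13=C14 and to the hindered vinyl group deactivated by the allylic lactone oxygen, from the α face opposite the axial C15 methyl, setting C11 and C12 as the cis diol.

**Step 9**
Reactants: 10 11α,12α-diol
Product: 11 11,12-acetonide of the vinyl lactone
Conditions: 2,2-dimethoxypropane, PPTS (cat.), CH2Cl2, rt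
Reagents that add atoms: 2,2-dimethoxypropane, COC(C)(C)OC
Why: Acid-catalysed transketalisation of the cis-1,2-diol to the isopropylidene acetal, with no change at any stereocentre.

**Step 10**
Reactants: 12 but-2-yn-1-ol
Product: 13 (Z)-3-iodobut-2-en-1-ol
Conditions: NaAlH2(OCH2CH2OMe)2, Et2O, 0 °C; then I2, −78 °C
Reagents that add atoms: iodine, [I][I]
Why: Hydroxyl-directed trans-hydroalumination of the propargylic alcohol places aluminium on the methyl-bearing carbon (future C5), and iodinolysis with retention gives the Z iodide with iodine cis to CH2OH.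

**Step 11**
Reactants: 13 (Z)-3-iodobut-2-en-1-ol
Product: 14 (Z)-tert-butyl[(3-iodobut-2-en-1-yl)oxy]dimethylsilane
Conditions: TBSCl, imidazole, CH2Cl2, rt
Reagents that add atoms: tert-butyldimethylsilyl chloride, CC(C)(C)[Si](C)(C)Cl
Why: Standard silylation of the primary allylic alcohol (silyl ether formation), which leaves the vinyl iodide and its geometry untouched.

**Step 12**
Reactants: 11 11,12-acetonide of the vinyl lactone; 14 (Z)-vinyl iodide TBS ether
Product: 16 lactone carrying the (5Z) C3–C7 chain (C7 OTBS), via B-alkyl-9-BBN adduct 15 (not isolated)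
Conditions: 9-BBN, THF, rt; then 14, PdCl2(dppf) (5 mol%), AsPh3, Cs2CO3, DMF/H2O, rt
Reagents that add atoms: none
Why: Anti-Markovnikov hydroboration of the monosubstituted vinyl group (the hindered ring alkene does not react with 9-BBN) followed by B-alkyl Suzuki–Miyaura coupling joins C4 to C5 with retention of the Z geometry of the vinyl iodide.

**Step 13**
Reactants: 16 lactone carrying the (5Z) C3–C7 chain; 17 3,3,3-triethoxyprop-1-yne
Product: 18 C2 hydroxy C9 ynone orthoester
Conditions: 17, n-BuLi, THF, −78 °C; then 16, −78 to −40 °C; aq. NH4Cl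
Reagents that add atoms: none
Why: Addition of a lithium acetylide to a γ-lactone stops at the tetrahedral lithium lactolate (so C10 is not exposed as a ketone α-carbon under base) and opens on work-up to the C2 hydroxy C9 ynone, the orthoester masking the future C19 ester.

**Step 14**
Reactants: 18 C2 hydroxy C9 ynone orthoester
Product: 20 (2R,9R)-diol ethyl ynoate, via orthoester carbinol 19 (not isolated)
Conditions: Ru[(R,R)-TsDPEN](p-cymene) (5 mol%), i-PrOH, rt; then PPTS, THF/H2O, rt
Reagents that add atoms: water, O
Why: Noyori asymmetric transfer hydrogenation of an alkynyl ketone, in which the (R,R) catalyst treats the alkynyl group like the aryl group of an aryl ketone and delivers hydride to give the 9R carbinol under reagent control, after which mild aqueous acid converts the orthoester into the ethyl ester.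

**Step 15**
Reactants: 20 (2R,9R)-diol ethyl ynoate
Product: 21 2,7,9-tris(TBS) ethyl ynoate
Conditions: TBSOTf, 2,6-lutidine, CH2Cl2, −78 to 0 °C
Reagents that add atoms: tert-butyldimethylsilyl triflate, CC(C)(C)[Si](C)(C)OS(=O)(=O)C(F)(F)F
Why: Silylation with a silyl triflate is strong enough for the two hindered secondary hydroxyls at C2 and C9 and avoids the stronger amine bases that isomerise γ-hydroxy ynoates.

**Step 16**
Reactants: 21 2,7,9-tris(TBS) ethyl ynoate
Product: 23 C8 ketone β-keto ethyl ester (C17 H2), via pyrrolidine enamino ester 22 (not isolated)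
Conditions: pyrrolidine, MeCN, rt; then AcOH/H2O/THF, rt
Reagents that add atoms: water, O
Why: Conjugate addition of a secondary amine to the ynoate occurs at C8, the β-carbon, and hydrolysis of the resulting vinylogous carbamate places the ketone at C8 (regioselective formal hydration of an alkynoate).

**Step 17**
Reactants: 23 β-keto ethyl ester
Product: 24 α-methyl β-keto ethyl ester (C17 epimers)
Conditions: MeI (1.1 equiv), K2CO3, acetone, rt
Reagents that add atoms: iodomethane, CI
Why: C-alkylation of the β-keto ester enolate with iodomethane introduces C18 at C17; the new centre is epimerisable and both epimers are carried on.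

**Step 18**
Reactants: 24 α-methyl β-keto ethyl ester
Product: 25 C7 primary allylic alcohol (C2 and C9 still OTBS)
Conditions: HF·pyridine, pyridine, THF, 0 °C
Reagents that add atoms: none
Why: Buffered HF·pyridine cleaves the unhindered primary allylic silyl ether much faster than the two hindered secondary ones (selective desilylation).

**Step 19**
Reactants: 25 C7 primary allylic alcohol
Product: 26 seco C7 (Z)-enal with the C8 ketone as α-methyl β-keto ethyl ester
Conditions: MnO2 (excess), CH2Cl2, rt
Reagents that add atoms: none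
Why: MnO2 oxidises only the allylic alcohol and, being neutral, should leave the Z geometry and the β-keto ester intact (allylic oxidation).

**Step 20**
Reactants: 26 seco C7 (Z)-enal β-keto ester
Product: 28 protected lactone with the ten-membered ring closed and free C8 hydroxyl, via cis-diol ethyl ester 27 (not isolated)
Conditions: SmI2 (3 equiv), THF, 0.002 M, slow addition of 26, −78 to 20 °C; aq. NH4Cl
Reagents that add atoms: none
Why: Divalent samarium transfers one electron to the conjugated aldehyde, the most easily reduced carbonyl of 26, and the trivalent samarium bound to the ketyl oxygen also binds the C8 ketone and the C19 ester carbonyl, so that C7 (not C5, which would have to bond as a hindered tertiary carbon outside this chelate) adds to C8; a second electron gives the samarium cis-diolate of 27. The closest known reaction type is the SmI2 keto–aldehyde pinacol cyclisation of oxoalkyl β-keto esters and its medium-ring variants, followed by acyl transfer from the ester to the new alkoxide. The ten-membered ring closes by ketyl–carbonyl addition (C7–C8) under high dilution, the Z C5=C6 alkene and ring A holding C7 near C8, and the γ-lactone closes 5-exo-trig by attack of O7 on C19 with loss of ethoxide. C7 and C8 are set together: the samarium bridge puts O7 and O8 on the same face of the new ring (cis diol), and C8 is attacked anti to the C9–O bond (polar Felkin–Anh), which is why C9 carries a non-chelating silyl ether, a chelating ether favouring the opposite C8 epimer; C17 equilibrates through the lactone enol to the epimer with methyl trans to C9. The step needs reduction of the enal in preference to the α-silyloxy ketone (no HMPA, low temperature), bonding through C7, retention of the Z alkene, and the C7/C8 facial selectivity described.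

**Step 21**
Reactants: 28 protected lactone
Product: 29 pentaol (C2, C8, C9, C11, C12 hydroxyls)
Conditions: HF (48% aq.), MeCN, 0 °C to rt
Reagents that add atoms: none
Why: Aqueous HF in acetonitrile removes both silyl ethers and hydrolyses the isopropylidene acetal in one operation (acidic global deprotection) under conditions too mild to ionise the allylic C7–O bond of the lactone.

**Step 22**
Reactants: 29 pentaol
Product: 30 CNP0129620.2 (2,9,12-triacetate)
Conditions: Ac2O, pyridine, DMAP (cat.), CH2Cl2, rt
Reagents that add atoms: acetic anhydride, CC(=O)OC(C)=O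
Why: DMAP-catalysed acylation acetylates the three secondary hydroxyls at C2, C9 and C12, whereas the tertiary C8 and C11 hydroxyls do not react under these conditions.

**Compound list**
1 | pent-1-en-3-one | C=CC(=O)CC | starting material
2 | (Z)-3-[(tert-butyldimethylsilyl)oxy]penta-1,3-diene | C=C/C(O[Si](C)(C)C(C)(C)C)=C/C | intermediate
3 | ethyl (E)-3-methyl-4-oxobut-2-enoate | CCOC(=O)/C=C(C)/C=O | starting material
4 | ethyl 3-[(tert-butyldimethylsilyl)oxy]-6-formyl-2,6-dimethylcyclohex-3-ene-1-carboxylate (formyl and ester trans; ring C2 = briarane C11, both epimers) | O=C[C@@]2(C)CC=C(O[Si](C)(C)C(C)(C)C)C(C)[C@@H]2C(=O)OCC | intermediate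
5 | ethyl 6-formyl-2,6-dimethyl-3-oxocyclohex-4-ene-1-carboxylate (C11 epimers) | O=C[C@@]2(C)C=CC(=O)C(C)[C@@H]2C(=O)OCC | intermediate
6 | ethyl 6-formyl-2,6-dimethyl-3-[(trifluoromethanesulfonyl)oxy]cyclohexa-2,4-diene-1-carboxylate | O=C[C@@]2(C)C=CC(OS(=O)(=O)C(F)(F)F)=C(C)[C@@H]2C(=O)OCC | intermediate
7 | ethyl 6-formyl-2,6-dimethylcyclohexa-2,4-diene-1-carboxylate | O=C[C@@]2(C)C=CC=C(C)[C@@H]2C(=O)OCC | intermediate
8 | ethyl 6-[(1R)-1-hydroxyprop-2-en-1-yl]-2,6-dimethylcyclohexa-2,4-diene-1-carboxylate | C=C[C@@H](O)[C@@]2(C)C=CC=C(C)[C@@H]2C(=O)OCC | intermediate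
9 | trans-fused C2–O–C9 γ-lactone of the ring A 11,13-diene, C2 vinyl (3a,7-dimethyl-3-vinyl-3a,7a-dihydro-2-benzofuran-1(3H)-one skeleton) | C=C[C@H]3OC(=O)[C@H]2C(C)=CC=C[C@@]23C | intermediate
10 | 11α,12α-dihydroxy C13=C14 vinyl lactone | C=C[C@H]3OC(=O)[C@H]2[C@](C)(O)[C@H](O)C=C[C@@]23C | intermediate
11 | 11,12-O-isopropylidene vinyl lactone | C=C[C@H]3OC(=O)[C@H]2[C@]4(C)OC(C)(C)O[C@@H]4C=C[C@@]23C | intermediate
12 | but-2-yn-1-ol | CC#CCO | starting material
13 | (Z)-3-iodobut-2-en-1-ol | C/C(I)=C/CO | intermediate
14 | (Z)-tert-butyl[(3-iodobut-2-en-1-yl)oxy]dimethylsilane | C/C(I)=C/CO[Si](C)(C)C(C)(C)C | intermediate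
15 | B-alkyl-9-BBN adduct of 11 (boron on C4) | B5(CC[C@H]3OC(=O)[C@H]2[C@]4(C)OC(C)(C)O[C@@H]4C=C[C@@]23C)C6CCCC5CCC6 | intermediate
16 | acetonide lactone with the (5Z)-CH2CH2C(CH3)=CHCH2OTBS chain on C2 | CC(C)(C)[Si](C)(C)OC/C=C(C)\CC[C@H]3OC(=O)[C@H]2[C@]4(C)OC(C)(C)O[C@@H]4C=C[C@@]23C | intermediate
17 | 3,3,3-triethoxyprop-1-yne | C#CC(OCC)(OCC)OCC | starting material
18 | C2 hydroxy C9 ynone with triethyl orthoester terminus | CC(C)(C)[Si](C)(C)OC/C=C(C)\CC[C@@H](O)[C@@]2(C)C=C[C@H]4OC(C)(C)O[C@@]4(C)[C@@H]2C(=O)C#CC(OCC)(OCC)OCC | intermediate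
19 | (2R,9R)-diol with triethyl orthoester terminus | CC(C)(C)[Si](C)(C)OC/C=C(C)\CC[C@@H](O)[C@@]2(C)C=C[C@H]4OC(C)(C)O[C@@]4(C)[C@@H]2[C@@H](O)C#CC(OCC)(OCC)OCC | intermediate
20 | (2R,9R)-diol ethyl ynoate | CC(C)(C)[Si](C)(C)OC/C=C(C)\CC[C@@H](O)[C@@]2(C)C=C[C@H]4OC(C)(C)O[C@@]4(C)[C@@H]2[C@@H](O)C#CC(=O)OCC | intermediate
21 | 2,7,9-tris(TBS) ethyl ynoate | CC(C)(C)[Si](C)(C)OC/C=C(C)\CC[C@@H](O[Si](C)(C)C(C)(C)C)[C@@]2(C)C=C[C@H]4OC(C)(C)O[C@@]4(C)[C@@H]2[C@@H](O[Si](C)(C)C(C)(C)C)C#CC(=O)OCC | intermediate
22 | C8 pyrrolidine enamino ester | CC(C)(C)[Si](C)(C)OC/C=C(C)\CC[C@@H](O[Si](C)(C)C(C)(C)C)[C@@]2(C)C=C[C@H]4OC(C)(C)O[C@@]4(C)[C@@H]2[C@@H](O[Si](C)(C)C(C)(C)C)/C(N5CCCC5)=C\C(=O)OCC | intermediate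
23 | C8 ketone β-keto ethyl ester (C17 H2) | CC(C)(C)[Si](C)(C)OC/C=C(C)\CC[C@@H](O[Si](C)(C)C(C)(C)C)[C@@]2(C)C=C[C@H]4OC(C)(C)O[C@@]4(C)[C@@H]2[C@@H](O[Si](C)(C)C(C)(C)C)C(=O)CC(=O)OCC | intermediate
24 | α-methyl β-keto ethyl ester (C17 epimers) | CC(C)(C)[Si](C)(C)OC/C=C(C)\CC[C@@H](O[Si](C)(C)C(C)(C)C)[C@@]2(C)C=C[C@H]4OC(C)(C)O[C@@]4(C)[C@@H]2[C@@H](O[Si](C)(C)C(C)(C)C)C(=O)C(C)C(=O)OCC | intermediate
25 | C7 allylic alcohol (C17 epimers) | OC/C=C(C)\CC[C@@H](O[Si](C)(C)C(C)(C)C)[C@@]2(C)C=C[C@H]4OC(C)(C)O[C@@]4(C)[C@@H]2[C@@H](O[Si](C)(C)C(C)(C)C)C(=O)C(C)C(=O)OCC | intermediate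
26 | seco C7 (Z)-enal, C8 ketone as α-methyl β-keto ethyl ester, C2 and C9 OTBS, 11,12-acetonide (C17 epimers) | O=C/C=C(C)\CC[C@@H](O[Si](C)(C)C(C)(C)C)[C@@]2(C)C=C[C@H]4OC(C)(C)O[C@@]4(C)[C@@H]2[C@@H](O[Si](C)(C)C(C)(C)C)C(=O)C(C)C(=O)OCC | intermediate
27 | ten-membered 7,8-cis-diol ethyl ester | CC(C)(C)[Si](C)(C)O[C@@H]1[C@H]2[C@]3(C)OC(C)(C)O[C@@H]3C=C[C@]2(C)[C@H](O[Si](C)(C)C(C)(C)C)CC/C(C)=C\[C@H](O)[C@@]1(O)C(C)C(=O)OCC | intermediate
28 | protected target: 2,9-bis(TBS) 11,12-acetonide lactone with free C8 hydroxyl | CC(C)(C)[Si](C)(C)O[C@@H]1[C@H]2[C@]3(C)OC(C)(C)O[C@@H]3C=C[C@]2(C)[C@H](O[Si](C)(C)C(C)(C)C)CC/C(C)=C\[C@@H]2OC(=O)[C@H](C)[C@]21O | intermediate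
29 | 2,8,9,11,12-pentaol lactone | O[C@@H]1[C@H]2[C@](C)(O)[C@H](O)C=C[C@]2(C)[C@H](O)CC/C(C)=C\[C@@H]2OC(=O)[C@H](C)[C@]21O | intermediate
30 | CNP0129620.2 (2,9,12-triacetoxy-8,11-dihydroxy briarane lactone) | CC(=O)O[C@@H]1[C@H]2[C@](C)(O)[C@H](OC(C)=O)C=C[C@]2(C)[C@H](OC(C)=O)CC/C(C)=C\[C@@H]2OC(=O)[C@H](C)[C@]21O | target

**Step count**
Total: 22 steps. Longest linear sequence: 20 steps (steps 1–9 and 12–22, from pent-1-en-3-one); the vinyl iodide branch is 2 steps (steps 10–11).

**Steps most likely to fail**

Step 20 (ring closure and lactonisation). The enal ketyl may bond through C5 or dimerise, the Z alkene may isomerise at the ketyl stage, the C9–O bond of the α-silyloxy ketone may be cleaved reductively, the ketone may be held back as a samarium enolate, or C8 may be attacked on the wrong face. Fallback, from 26 back to 28: the keto-enal is cyclised by a low-valent titanium pinacol coupling held at the diol stage (McMurry-type, TiCl3(DME)1.5, Zn–Cu couple, DME, 0 °C, slow addition). Both carbonyl oxygens are then bound to the titanium surface before the C7–C8 bond forms, so no free conjugated ketyl is needed and no acyl transfer has to occur in the reducing medium. The cis-diol ethyl ester 27 is isolated and lactonised separately (PPTS, CH2Cl2) to give 28. This fallback makes no compound outside the list (none, F0).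

Step 8 (dihydroxylation). Osmylation may occur at the C2 vinyl group or on the β face of the diene, giving the wrong diol. Fallback, from 9 back to 10: the diene alone is addressed with singlet oxygen (O2, hν, tetraphenylporphyrin, CH2Cl2, 0 °C), which does not react with the vinyl group and should add across C11/C14 from the α face to give the 11,14-endoperoxide F1. Kornblum–DeLaMare rearrangement (Et3N, CH2Cl2) opens it through the only available C14–H to the 11α-hydroxy C12=C13 C14 enone F2. Hydroxyl-directed nucleophilic epoxidation (H2O2, NaOH, MeOH, 0 °C) gives the 12α,13α-epoxy ketone F3. Wharton transposition (N2H4·H2O, AcOH cat., MeOH) then moves the oxygen to C12 and the alkene to C13=C14, giving diol 10.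

Step 2 (Diels–Alder reaction). Enantiofacial control may be low with the trisubstituted dienophile, cycloaddition may be slow, or the silyl dienol ether may be consumed by an aldol-type side reaction at the aldehyde. Fallback, from 3 back to 5: commercial (E)-1-(dimethylamino)pent-1-en-3-one is O-silylated (NaN(SiMe3)2, TBSCl, THF, −78 °C) to the far more nucleophilic (1E,3Z)-1-amino-3-silyloxy diene F4. This diene should add to 3 at low temperature with the same regiochemistry under a chiral (R,R)-(salen)CrSbF6 catalyst (trivalent chromium, 5 mol%, CH2Cl2, −40 °C) to give the amino cycloadduct F5. Aqueous HF in MeCN then removes the silyl group and eliminates dimethylamine to give enone 5 directly, so that step 3 is not needed.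

**Further compounds**
F0 | step 20 | none | none
F1 | step 8 | 11α,14α-epidioxy C12=C13 vinyl lactone (endoperoxide) | C=C[C@H]3OC(=O)[C@H]2[C@@]4(C)C=C[C@H](OO4)[C@@]23C
F2 | step 8 | 11α-hydroxy C12=C13 C14 enone vinyl lactone | C=C[C@H]3OC(=O)[C@H]2[C@](C)(O)C=CC(=O)[C@@]23C
F3 | step 8 | 11α-hydroxy 12α,13α-epoxy C14 ketone vinyl lactone | C=C[C@H]3OC(=O)[C@H]2[C@](C)(O)[C@@H]4O[C@@H]4C(=O)[C@@]23C
F4 | step 2 | (1E,3Z)-3-[(tert-butyldimethylsilyl)oxy]-N,N-dimethylpenta-1,3-dien-1-amine | CN(C)/C=C/C(O[Si](C)(C)C(C)(C)C)=C/C
F5 | step 2 | ethyl 3-[(tert-butyldimethylsilyl)oxy]-5-(dimethylamino)-6-formyl-2,6-dimethylcyclohex-3-ene-1-carboxylate (C11 and C14 epimers) | O=C[C@@]2(C)C(N(C)C)C=C(O[Si](C)(C)C(C)(C)C)C(C)[C@@H]2C(=O)OCC
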